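If a curve in percent does not shift with the charge, the gas being held, a count of turnovers read on one flask can be carried to the next flask at that gas. We count turnovers: minus the natural logarithm of the fraction of electrophile left.

| setting | dawn | dusk | flask |
|---|---|---|---|
| electrophile | 0.14 M | 0.22 M | 0.10 M |
| gas | 7.3 mM (held) | 7.3 mM (held) | 7.3 mM (held) |
| remark | run made earlier | run made earlier |  |
| time |  |  | 2.5 d |

- dawn (time / d: product / %, electrophile / %): 0.167: 2.5, 97.8; 0.500: 12.1, 89.9; 0.833: 16.1, 83.6; 1.25: 22.2, 79.2; 2.08: 35.7, 64.3; 2.50: 42.8, 59.8
- dusk (time / d: product / %, electrophile / %): 0.167: 3.0, 97.6; 0.500: 8.8, 90.6; 0.833: 16.1, 84.2; 1.25: 20.8, 80.2; 2.08: 34.0, 66.1; 2.50: 37.6, 60.9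

(each reading ± 1 percentage point)

- the analysis behind the earlier runs scatters by 1 percentage point, standard deviation
- at the start none of the gas is in solution

1. amount of product in the flask at 2.5 d, in percent of the electrophile charged
2. amount of electrophile in the flask at 2.5 d, in percent of the electrophile charged

1. The charges of the dawn and dusk runs are 0.14 M and 0.22 M, yet at 2.50 d the electrophile reads 59.8% and 60.9%, a gap of 1.1 percentage points against a scatter of 1 point per reading.

2. First way, from electrophile left: dawn gives 0.206 d⁻¹, dusk 0.198 d⁻¹.

3. Second way, from product made, read as electrophile gone: dawn gives 0.223 d⁻¹, dusk 0.189 d⁻¹. This pair parts further than the first.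

4. Which cheats? At 2.08 d product and electrophile sum to 100.0% at dawn and 100.1% at dusk. At 2.50 d they sum to 102.6% and 98.50%. The two product readings at that time lie 5.2 points apart, wider than the 1.1 points between the electrophile readings, so we lean on the electrophile pair. Its mean is our turnovers per day, a pseudo-first-order constant, 0.202 d⁻¹.

5. Carried to the flask, 2.5 d makes 0.505 turnovers, which leaves 60.3% electrophile and gives 39.7% product.

The forecast, holding the reaction “essentially first order in electrophile”, says 59.5% electrophile and 40.5% product, its electrophile 0.80 points below ours.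

The flask gives 58.3% electrophile and 41.7% product, which the forecast meets within its margin. Its nucleophile, the dissolved gas, reads 0.00630 M at 0.250 d and 0.00662 M at 2.50 d. Our turnovers per day put the point where electrophile and product hold the same at 3.43 d; the flask reaches it at 3.19 d.

    nucleophile ⇌ dormant form (K = 30.0, k = 0.200 h⁻¹)
    crystals ⇌ acid set free, rate k2*(cs2 - [acid set free]) while solid is left; crystals form when [acid set free] > cs2 (solubility = 6.40 mM, k = 0.970 h⁻¹)
    gas ⇌ nucleophile, rate k3*(csat - [nucleophile]) (kL = 2.90 h⁻¹)
    electrophile + nucleophile → acid set free + product (k = 1.40 L mol⁻¹ h⁻¹)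
    nucleophile + acid set free ⇌ protonated nucleophile, settled at all times (K = 1.30 × 10⁵ L mol⁻¹)

For the same flask left until 6.0 d, 0.202 d⁻¹ gives 1.21 turnovers, so 29.8% electrophile. The computed flask holds 26.3%.

The numbers in the tables come from a simulation on assumed constants; noise was put on by code.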